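If I repeat these two flasks, I watch one ratio, not target by itself.

| setting | winter | midnight | Sunday's | Thursday's |
|---|---|---|---|---|
| starting material | 0.18 M (fed, over 30 min) | 0.18 M (fed, over 30 min) | 0.18 M (fed, over 30 min) | 0.18 M (fed, over 30 min) |
| reagent | 0.189 M | 0.189 M | 0.189 M | 0.189 M |
| free catalyst | 0.59 mM | 2.3 mM | 0.43 mM | 1.5 mM |
| temperature | −45 °C | −20 °C |  |  |
| remark | run made earlier; the fed solution adds 0.10 times the starting volume | run made earlier; the fed solution adds 0.10 times the starting volume | at −40 °C until 30 min, from then on at 0 °C; the fed solution adds 0.10 times the starting volume | at 0 °C throughout; the fed solution adds 0.10 times the starting volume |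
| time |  |  | 8.0 h | 8.0 h |

winter run (percent of the starting material charged)

| time / h | target / % | starting material / % |
|---|---|---|
| 0.500 | 6 | 93 |
| 1.33 | 15 | 82 |
| 2.50 | 21 | 65 |
| 4.00 | 23 | 48 |
| 6.00 | 23 | 35 |

midnight run (percent of the starting material charged)

| time / min | target / % | starting material / % |
|---|---|---|
| 20.0 | 25 | 12 |
| 60.0 | 49 | 0 |
| 120 | 50 | 2 |

(readings scatter by 1.5 percentage points)

- every charge counts on the volume at the start, and the solution that is fed holds the whole dose
- percentages count the whole charge, also what has not yet gone in

1. which one finishes higher in amount of target, in percent of the starting material charged ("neither" within 2 percentage points) (Sunday's / Thursday's / neither)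
2. amount of target at the end, in percent of the starting material charged, Sunday's
3. amount of target at the end, in percent of the starting material charged, Thursday's

1. The odd pair comes from the winter run. Target reads 23 % at 4.00 h and 23 % at 6.00 h, yet starting material falls from 48 % to 35 %. So starting material is still being used while target reads no gain, and the new material sits in a share the readings don't show.

2. In the midnight run at 120 min, that missing share over target is 0.960: this is the plateau ratio, charge less target and starting material, divided by target. Target holds from 49 % to 50 % there, so I read the plateau as an equilibrium, which means thermodynamic control.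

3. The winter ratio climbs from 1.26 to 1.83, so I take its plateau to lie higher still. Against 0.960, that gives a logarithmic fall of at least 0.0257 K⁻¹. If the logarithm of the ratio falls evenly with temperature, I reckon at 0 °C a ratio of at most 0.574, and target of at least 63.5 %.

4. The midnight run reads its plateau by 60.0 min, with c(free catalyst) charged at 2.3 mM. Scaling that time inversely with the charged c(free catalyst), and allowing nothing for the warmer bath, I reckon 5.35 h for Sunday's, less than its 7.50 h at 0 °C. For Thursday's I reckon 1.53 h. Both should reach the same ratio, so I say neither.

5. The forecast differs: 21 % for Sunday's, 50 % for Thursday's, and Thursday's ahead, with “Thursday wins, but the mechanism is uncertain”.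

6. The flasks give 74.3 % for Sunday's and 74.3 % for Thursday's, so the answer is neither.

    reagent + catalyst intermediate A → catalyst intermediate B (k = 13.0 L mol⁻¹ min⁻¹, Ea = 35.0 kJ mol⁻¹)
    catalyst intermediate C → free catalyst + target (k = 83.0 min⁻¹, Ea = 61.0 kJ mol⁻¹)
    target + free catalyst ⇌ isomer of the product + free catalyst, rate k3*[free catalyst]*[target] forward; the back reaction follows from the equilibrium constant (K = 3.60, k = 84.0 L mol⁻¹ min⁻¹, Ea = 41.0 kJ mol⁻¹, ΔH = −31.0 kJ mol⁻¹)
    starting material + free catalyst ⇌ catalyst intermediate A (K = 120 L mol⁻¹, k = 48.0 L mol⁻¹ min⁻¹, Ea = 38.0 kJ mol⁻¹, ΔH = 18.0 kJ mol⁻¹)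
    catalyst intermediate B → catalyst intermediate C (k = 9.90 min⁻¹, Ea = 51.0 kJ mol⁻¹)
    (constants at −40 °C)

7. At the end of Thursday's the missing share is isomer of the product, with a ratio to target of 0.346, below my limit of 0.574. From the reading of 0.960 at −20 °C to 0.346 at 0 °C, the logarithmic fall is 0.0510 K⁻¹. The neighbouring flask is Thursday's kept at 25 °C. Carrying the fall on to it, I reckon a ratio of 0.0967, hence 91.2 % target. That neighbouring flask ends with 9.93 % isomer of the product and 90.1 % target.

The readings are calculated on assumed constants, noise included.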